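In a one-step world, starting complex and incoming ligand give complex with one exchanged and nothing else, and 0.0600 M of ligand on 0.050 M of complex covers the full charge. The earlier runs show otherwise.

common to all: starting complex 0.050 M

| flask | incoming ligand | protic impurity | remark | time |
|---|---|---|---|---|
| eta | 0.060 M | 0.98 mM | run made earlier |  |
| delta | 0.060 M | 2.8 mM | run made earlier |  |
| theta | 0.060 M | 7 mM | run made earlier |  |
| ash | 0.0600 M | 1.00 mM |  | 20 h |
| birch | 0.0600 M | 2.00 mM |  | 20 h |
| maple | 0.0600 M | 4.00 mM |  | 20 h |
| alder | 0.0600 M | 8.00 mM |  | 20 h |

| run | time / h | complex with one exchanged / % |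
|---|---|---|
| eta | 2.00 | 13.7 |
| eta | 5.00 | 20.6 |
| eta | 10.0 | 27.8 |
| eta | 15.0 | 26.8 |
| eta | 20.0 | 27.0 |
| delta | 1.50 | 11.0 |
| delta | 3.00 | 15.2 |
| delta | 6.00 | 21.8 |
| delta | 10.0 | 25.1 |
| delta | 20.0 | 26.4 |
| theta | 4.00 | 19.8 |
| theta | 8.00 | 24.4 |
| theta | 12.0 | 25.7 |
| theta | 15.0 | 26.6 |
| theta | 20.0 | 24.3 |

(standard deviation of a reading: 1 percentage point)

- what was read earlier has a scatter of 1 percentage point, one standard deviation
- candidate steps: starting complex + incoming ligand <-> leaving ligand + complex with one exchanged; complex with one exchanged + incoming ligand <-> leaving ligand + complex with two exchanged; complex with two exchanged + incoming ligand <-> leaving ligand + complex with three exchanged; complex with three exchanged + incoming ligand <-> leaving ligand + complex with four exchanged; complex with one exchanged <-> isomer of the product; incoming ligand -> decomposition product; protic impurity + incoming ligand -> quenched reagent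
- "hardly changes" means that all values lie within two and a half points (for a concentration: within two and a half percent of the largest)

- amount of complex with one exchanged at the end, in percent of the starting complex charged for ash, birch, maple, alder, in this order
- how the row runs (falls, then rises / hardly changes / rises all the way / rises, then falls / falls all the way)

In the first instants, the candidate steps offer the ligand two partners, starting complex and protic impurity. The early readings are the eta run's 13.7 % at 2.00 h and the delta run's 11.0 % at 1.50 h, with 0.98 mM and 2.8 mM of impurity; they stand at different times, so the pair gives no direct comparison of the two flasks. In the middle, complex with one exchanged is an intermediate, exposed to a second exchange and to isomerisation, and the curve bends. Late on, the eta readings lie flat within their scatter: they go from 27.8 % at 10.0 h to 27.0 % at 20.0 h, a fall of 0.8 percentage points against a scatter of 1 point.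

Among the candidate steps the impurity appears in one, where it takes ligand one to one. The ligand budget of a flask is [incoming ligand] charged minus [protic impurity] charged, and the budget ratio of alder to ash is 0.881. Reckoned roughly as a slower clock, alder at 20 h stands where ash stands at 17.6 h. The eta readings on either side of that time are 26.8 % at 15.0 h and 27.0 % at 20.0 h. This reckoning gives a row flat within the scatter, flatter than the forecast below.

The forecast gives 27 %, 26.7 %, 26.2 % and 25.2 %, shape hardly changes: “so the row hardly changes”.

    starting complex + incoming ligand ⇌ leaving ligand + complex with one exchanged (K = 24.0, k = 1.40 /M/h)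
    complex with one exchanged + incoming ligand ⇌ leaving ligand + complex with two exchanged (K = 55.0, k = 1.20 /M/h)
    complex with two exchanged + incoming ligand ⇌ leaving ligand + complex with three exchanged (K = 26.0, k = 2.20 /M/h)
    complex with three exchanged + incoming ligand ⇌ leaving ligand + complex with four exchanged (K = 0.110, k = 0.690 /M/h)
    complex with one exchanged ⇌ isomer of the product (K = 0.830, k = 0.0680 /h)
    incoming ligand → decomposition product (k = 1.80 × 10⁻⁴ /h)
    protic impurity + incoming ligand → quenched reagent (k = 45.0 /M/h)

The flasks give 26.6 %, 26.5 %, 26.3 % and 25.8 %, shape hardly changes, a span of 0.8 points, so the two reckonings agree on the shape. In ash at 20.0 h, complex with one exchanged is made at 0.921 of the rate at which it is used up, each step taken net. Alder's budget ratio of 0.881 stands beside a leaving ligand ratio to ash of 0.888 at 20.0 h. For maple, the budget ratio to ash is 0.949, and the leaving ligand ratio at 20.0 h is 0.952.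

All runs stem from a simulated flask with constants of no real substance, noise included.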